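**Earlier runs.** In the south run the starting complex stands at 34.5% at the first reading, 5.00 min, and at 34.4% at 30.0 min, so its exchange has stopped moving by the first reading. The complex with three exchanged holds near 17.8% from 10.0 min on, while the complex with two exchanged sinks from 13.7% to 7.1% over the whole run.

| flask | starting complex | incoming ligand | temperature | remark | time |
|---|---|---|---|---|---|
| south | 0.040 M | 1.3 equiv | 65 °C | run made earlier |  |
| north | 0.056 M | 1.3 equiv | 76 °C | run made earlier |  |
| south-east | 0.088 M | 1.3 equiv | 65 °C | run made earlier |  |
| zeta | 0.040 M | 1.30 equiv (fed, over 20 min) |  | the addition at 30 °C, then warmed to 70 °C; the feed brings no volume worth counting | 30 min |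
| gamma | 0.040 M | 1.30 equiv | 70 °C | everything together at the start | 30 min |
| epsilon | 0.040 M (fed, over 20 min) | 1.30 equiv | 70 °C | all else is in the flask from the start; the feed brings no volume worth counting | 30 min |
| beta | 0.040 M | 1.30 equiv (fed, over 20 min) | 70 °C | all else is in the flask from the start; the feed brings no volume worth counting | 30 min |

- south (time / min: complex with two exchanged / %, complex with three exchanged / %, starting complex / %): 5.00: 13.7, 15.9, 34.5; 10.0: 11.6, 17.1, 34.1; 15.0: 9.3, 17.1, 34.6; 20.0: 8.6, 18.3, 34.6; 25.0: 6.9, 17.7, 35.9; 30.0: 7.1, 17.8, 34.4
- north (time / min: complex with two exchanged / %, complex with three exchanged / %, starting complex / %): 5.00: 8.0, 18.0, 37.9; 10.0: 5.6, 17.4, 37.8; 15.0: 4.2, 19.0, 37.9; 20.0: 3.6, 17.5, 37.8; 25.0: 3.7, 18.2, 37.9; 30.0: 3.2, 18.0, 38.5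
- south-east (time / min: complex with two exchanged / %, complex with three exchanged / %, starting complex / %): 5.00: 11.2, 18.3, 37.5; 10.0: 8.5, 19.7, 37.8; 15.0: 7.9, 19.0, 38.2; 20.0: 5.7, 18.6, 37.8; 25.0: 6.2, 18.6, 38.0; 30.0: 5.6, 18.9, 39.2

(readings scatter by 0.5 percentage points)

- the numbers in the tables scatter with a standard deviation of 0.5 percentage points

- the flask that comes out highest in share of complex with two exchanged in complex with two exchanged plus complex with three exchanged, or "all alike" when all lie within 1.5 percentage points (zeta / gamma / epsilon / beta / all alike)
- share of complex with two exchanged in complex with two exchanged plus complex with three exchanged at the end, zeta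
- share of complex with two exchanged in complex with two exchanged plus complex with three exchanged at the end, gamma
- share of complex with two exchanged in complex with two exchanged plus complex with three exchanged at the end, epsilon
- share of complex with two exchanged in complex with two exchanged plus complex with three exchanged at the end, beta

**Settling time.** The large amount holds still, so the reckoning follows the small correction: the excess of complex with two exchanged over its final level. Drops across equal intervals give its half-life without that level being known. In the south run the drops are 4.4 points and then 2.4 points, which reads as 11.4 min. In the north run, both hotter and more concentrated, the drops are 2.4 points and 1.4 points, which reads as a shorter 6.43 min. The geometric mean for 70 °C, roughly midway, is 8.57 min: the settling half-time (relaxation half-life), the time in which that excess halves. It is a reading, and each value behind it scatters by 0.5 points.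

**The ladder.** First comes the exchange, over within 5.00 min in the south run. Next comes settling, then the feed of 20 min, then the reading at 30 min. Gamma has 3.50 half-times from the start, which leaves 8.84% of an excess. Beta and zeta have 1.17 hot half-times after the feed ends, which leaves 44.5% of an excess formed at that moment. For such an excess this reckoning puts beta and zeta above gamma, but it does not separate them.

**The forecast.** The forecast gives zeta 45%, gamma 22%, epsilon 9% and beta 27%, and names zeta as highest, citing “a short hot period for drainage”. It goes beyond the reckoning above by placing zeta over beta.

**The result.** Zeta gives 33.1%, gamma 20.4%, epsilon 16.3% and beta 38.0%, so the highest is beta.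

    complex with three exchanged + incoming ligand ⇌ leaving ligand + complex with four exchanged (K = 5.40, k = 0.300 /M/s, Ea = 70.0 kJ/mol, ΔH = −24.0 kJ/mol)
    complex with two exchanged + incoming ligand ⇌ leaving ligand + complex with three exchanged (K = 56.0, k = 0.800 /M/s, Ea = 66.0 kJ/mol, ΔH = 7.00 kJ/mol)
    complex with two exchanged ⇌ isomer of the product (K = 4.10, k = 0.00100 /s, Ea = 115 kJ/mol, ΔH = −29.0 kJ/mol)
    starting complex + incoming ligand ⇌ leaving ligand + complex with one exchanged (K = 7.30, k = 0.550 /M/s, Ea = 66.0 kJ/mol, ΔH = −44.0 kJ/mol)
    complex with one exchanged + incoming ligand ⇌ leaving ligand + complex with two exchanged (K = 4.90, k = 0.830 /M/s, Ea = 63.0 kJ/mol, ΔH = −27.0 kJ/mol)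
    leaving ligand → by-product carried off (k = 0.00570 /s, Ea = 90.0 kJ/mol)
    (constants at 70 °C)

**The excess.** At 30.0 min beta and zeta hold 8.80% and 8.69% of complex with two exchanged, but beta holds less complex with three exchanged, 14.4% against 17.6%. The state at 300 min lies 31.5 settling half-times later, so it serves as the level. Beta stands 4.4 points above it 1.17 half-times after the feed ends, and gamma 1.4 points above it 3.50 half-times from the start. At 300 min the share in beta is 23.2%.

The numbers in the tables were computed with made-up constants; scatter was added.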